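Everything rests on cutting the tetrahydrofuran at its O–CH2 bond and at the bond between the CH(CH2OH) carbon and the carbinol carbon C(OH)(benzyl). That carbinol carbon is flanked by two CH2 groups (ring OCH2 and benzylic CH2), so it is a masked symmetric ketone, 1,3-dichloroacetone. In the key step the dilithium dianion of an enantiopure β-aryl-β-hydroxy ester, which already carries the complete threo aryl glycerol ether, adds to this ketone; the benzylic alkoxide then closes the tetrahydrofuran on one CH2Cl arm and the tertiary alkoxide closes an oxirane on the other. An aryl cuprate later turns the spiro-epoxide into the benzyl carbinol. The ring stereocentres are relayed from the benzylic carbinol set by asymmetric transfer hydrogenation.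

Key step: step 7

Remark: "aryl A" = 4-{[(4R,5R)-4-[4-(benzyloxy)-3-methoxyphenyl]-2,2-dimethyl-1,3-dioxan-5-yl]oxy}-3-methoxyphenyl. Tetrahydrofuran locants in all names and Why lines: O1, C2 (aryl), C3 (ester or CH2OH), C4 (carbinol), C5 (OCH2).
Assumption: the acylated auxiliary 1 is taken as a purchasable reagent.

Step 1
Reactants: 1 (4S)-4-benzyl-3-(chloroacetyl)oxazolidin-2-one; 2 methyl 4-hydroxy-3-methoxybenzoate (methyl vanillate)
Product: 3 methyl 4-{2-[(4S)-4-benzyl-2-oxooxazolidin-3-yl]-2-oxoethoxy}-3-methoxybenzoate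
Conditions: K2CO3, KI (10 mol %), acetone, 50 °C
Reagents that add atoms: none
Why: Williamson ether synthesis, the phenoxide displacing the activated α-chloride of the imide by SN2 without touching the auxiliary stereocentre.

Step 2
Reactants: 3 methyl 4-{2-[(4S)-4-benzyl-2-oxooxazolidin-3-yl]-2-oxoethoxy}-3-methoxybenzoate; 4 4-(benzyloxy)-3-methoxybenzaldehyde
Product: 6 methyl 4-{[(1R,2S)-1-[4-(benzyloxy)-3-methoxyphenyl]-3-[(4S)-4-benzyl-2-oxooxazolidin-3-yl]-1-hydroxy-3-oxopropan-2-yl]oxy}-3-methoxybenzoate, via boron enolate 5 (not isolated)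
Conditions: Bu2BOTf, iPr2NEt, CH2Cl2, −78 to 0 °C; then 4, −78 to 0 °C; pH 7 buffer, MeOH, 30% H2O2
Reagents that add atoms: none
Why: Evans syn aldol reaction, in which the (Z)-boron enolate reacts through a Zimmerman–Traxler chair on the face away from the benzyl group of the (S)-auxiliary and so should set both new centres as the threo adduct.

Step 3
Reactants: 6 Evans syn aldol adduct
Product: 7 methyl 4-{[(1R,2R)-1-[4-(benzyloxy)-3-methoxyphenyl]-1,3-dihydroxypropan-2-yl]oxy}-3-methoxybenzoate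
Conditions: NaBH4, THF/H2O (4:1), 0 to 25 °C
Reagents that add atoms: none
Why: Reductive cleavage of the N-acyloxazolidinone to the primary alcohol (the imide carbonyl is far more electrophilic than the benzoate), both stereocentres being retained.

Step 4
Reactants: 7 threo diol
Product: 8 methyl 4-{[(4R,5R)-4-[4-(benzyloxy)-3-methoxyphenyl]-2,2-dimethyl-1,3-dioxan-5-yl]oxy}-3-methoxybenzoate
Conditions: 2,2-dimethoxypropane, PPTS (cat.), CH2Cl2, 25 °C
Reagents that add atoms: 2,2-dimethoxypropane COC(C)(C)OC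
Why: Acid-catalysed transketalisation to the six-membered acetonide of the 1,3-diol, which masks both hydroxyl groups for the strongly basic steps.

Step 5
Reactants: 8 acetonide methyl ester
Product: 9 tert-butyl 3-(aryl A)-3-oxopropanoate
Conditions: tert-butyl acetate, LiN(iPr)2 (3 equiv each), THF, −78 to 0 °C; sat. NH4Cl
Reagents that add atoms: tert-butyl acetate CC(=O)OC(C)(C)C
Why: Crossed Claisen condensation of the lithium enolate of tert-butyl acetate with the non-enolisable aryl ester, the β-keto ester being shielded from further attack as its enolate.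

Step 6
Reactants: 9 tert-butyl 3-(aryl A)-3-oxopropanoate
Product: 10 tert-butyl (3S)-3-(aryl A)-3-hydroxypropanoate
Conditions: RuCl(p-cymene)[(S,S)-TsDPEN] (1 mol %), HCO2Na, H2O/EtOAc, 40 °C
Reagents that add atoms: none
Why: Noyori–Ikariya asymmetric transfer hydrogenation of the aryl ketone, the (S,S)-catalyst delivering hydride to the face that gives the (S)-carbinol as it does for acetophenone, which sets C2 of the tetrahydrofuran.

Step 7
Reactants: 10 tert-butyl (3S)-3-(aryl A)-3-hydroxypropanoate; 11 1,3-dichloropropan-2-one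
Product: 15 tert-butyl (3R,6S,7S)-6-(aryl A)-1,5-dioxaspiro[2.4]heptane-7-carboxylate (oxirane oxygen, ester and aryl group all cis on the tetrahydrofuran), via dilithium dianion 12 (not isolated), via dilithium dialkoxide 13 (not isolated), via chloromethyl tetrahydrofuran alkoxide 14 (not isolated)
Conditions: LiN(iPr)2 (2.2 equiv), THF, −78 to −20 °C; 11, −78 °C; then DMPU, −78 to 25 °C; sat. NH4Cl
Reagents that add atoms: none
Why: The chelated dianion 12 adds through C3 to the carbonyl of 11 (symmetric, unhindered, activated by two α-chlorine atoms) to give dialkoxide 13; on warming the benzylic alkoxide displaces chloride from one CH2Cl arm (tetrahydrofuran, 5-exo-tet, O1–C5 bond) and the tertiary alkoxide then closes the oxirane on the other arm (3-exo-tet). The closest known reaction types are the Fráter–Seebach hydroxyalkylation of β-hydroxy ester dianions and the chlorohydrin-to-ether Williamson closure, the whole being the saturated dianionic counterpart of the interrupted Feist–Benary annulation. C2 is untouched, and C3 is set by attack on the enolate face anti to the aryl group of the six-membered lithium chelate, which should place ester and aryl cis on the new ring (corrected in step 10). C4 is not stereogenic in 13 and is set by which of the two diastereotopic CH2Cl arms the ether closure uses: in the favoured transition state the C4–O–Li oxygen should stay chelated to the cis ester carbonyl and the spectator CH2Cl arm lie trans to the ester, so the oxirane oxygen ends cis to ester and aryl. The step needs carbonyl addition to beat enolisation and SN2 alkylation of 11, which low temperature and the high electrophilicity of the ketone should secure, and ether closure to precede oxirane closure.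

Step 8
Reactants: 15 spiro-epoxide; 16 1-(benzyloxy)-4-bromo-2-methoxybenzene
Product: 18 tert-butyl (2S,3S,4S)-2-(aryl A)-4-[4-(benzyloxy)-3-methoxybenzyl]-4-hydroxytetrahydrofuran-3-carboxylate, via aryl Grignard reagent 17 (not isolated)
Conditions: 16, Mg, THF, 25 °C; then CuI (copper monoiodide, 10 mol %), 15, THF, −40 to 0 °C; sat. NH4Cl
Reagents that add atoms: none
Why: Copper-catalysed SN2 opening of the 2,2-disubstituted oxirane at its CH2 carbon by the aryl Grignard reagent, which breaks no bond to C4 (configuration kept) while the tert-butyl ester should resist addition.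

Step 9
Reactants: 18 tertiary alcohol
Product: 19 tert-butyl (2S,3S,4S)-2-(aryl A)-4-[4-(benzyloxy)-3-methoxybenzyl]-4-[(triethylsilyl)oxy]tetrahydrofuran-3-carboxylate
Conditions: TESOTf, 2,6-lutidine, CH2Cl2, −40 to 0 °C
Reagents that add atoms: triethylsilyl trifluoromethanesulfonate CC[Si](CC)(CC)OS(=O)(=O)C(F)(F)F
Why: Silylation of the tertiary alcohol, which blocks retro-aldol cleavage in the next step and makes the oxygen substituent at C4 bulky.

Step 10
Reactants: 19 silyl ether with cis-2,3 ester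
Product: 20 tert-butyl (2S,3R,4S)-2-(aryl A)-4-[4-(benzyloxy)-3-methoxybenzyl]-4-[(triethylsilyl)oxy]tetrahydrofuran-3-carboxylate
Conditions: KOtBu (0.3 equiv), tBuOH/THF, 25 to 40 °C
Reagents that add atoms: none
Why: Thermodynamic epimerisation α to the ester through the enolate, which should move the C3 ester from the face it shares with the C2 aryl and C4 silyloxy groups to the face of the benzyl group (trans-2,3), ring opening being the stereoelectronically disfavoured reverse of a 5-endo-trig closure.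

Step 11
Reactants: 20 trans-2,3 ester
Product: 21 {(2S,3R,4S)-2-(aryl A)-4-[4-(benzyloxy)-3-methoxybenzyl]-4-[(triethylsilyl)oxy]tetrahydrofuran-3-yl}methanol
Conditions: LiAlH4, THF, 0 °C; Fieser work-up
Reagents that add atoms: none
Why: Hydride reduction of the ester to the primary alcohol, which touches no stereocentre and leaves silyl ether and acetonide in place.

Step 12
Reactants: 21 silyl ether acetonide
Product: 22 (2S,3R,4S)-2-(4-{[(1R,2R)-1-[4-(benzyloxy)-3-methoxyphenyl]-1,3-dihydroxypropan-2-yl]oxy}-3-methoxyphenyl)-4-[4-(benzyloxy)-3-methoxybenzyl]-3-(hydroxymethyl)tetrahydrofuran-4-ol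
Conditions: 1 M aq. HCl/THF (1:4), 25 °C
Reagents that add atoms: none
Why: Acid hydrolysis of the acetonide and the triethylsilyl ether, dilute acid at room temperature being expected to leave the benzylic C–O bonds intact.

Step 13
Reactants: 22 bis(benzyl ether)
Product: 23 target, (2S,3R,4S)-2-(4-{[(1R,2R)-1,3-dihydroxy-1-(4-hydroxy-3-methoxyphenyl)propan-2-yl]oxy}-3-methoxyphenyl)-4-(4-hydroxy-3-methoxybenzyl)-3-(hydroxymethyl)tetrahydrofuran-4-ol
Conditions: H2 (1 atm), Pd/C (10 wt % palladium on carbon), EtOAc/EtOH, 25 °C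
Reagents that add atoms: none
Why: Hydrogenolysis of the two aryl benzyl ethers under neutral conditions, which should spare the benzylic alcohol and the benzylic ring ether.

Compound list
1 | (4S)-4-benzyl-3-(chloroacetyl)oxazolidin-2-one | O=C1OC[C@H](Cc2ccccc2)N1C(=O)CCl | starting material
2 | methyl 4-hydroxy-3-methoxybenzoate | COC(=O)c1ccc(O)c(OC)c1 | starting material
3 | methyl 4-{2-[(4S)-4-benzyl-2-oxooxazolidin-3-yl]-2-oxoethoxy}-3-methoxybenzoate | COC(=O)c1ccc(OCC(=O)N2[C@@H](Cc3ccccc3)COC2=O)c(OC)c1 | intermediate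
4 | 4-(benzyloxy)-3-methoxybenzaldehyde | O=Cc1ccc(OCc2ccccc2)c(OC)c1 | starting material
5 | (Z)-dibutylboron enolate of 3 (not isolated) | CCCCB(CCCC)O/C(=C\Oc1ccc(C(=O)OC)cc1OC)N1[C@@H](Cc2ccccc2)COC1=O | intermediate
6 | methyl 4-{[(1R,2S)-1-[4-(benzyloxy)-3-methoxyphenyl]-3-[(4S)-4-benzyl-2-oxooxazolidin-3-yl]-1-hydroxy-3-oxopropan-2-yl]oxy}-3-methoxybenzoate | COC(=O)c1ccc(O[C@H](C(=O)N2[C@@H](Cc3ccccc3)COC2=O)[C@H](O)c2ccc(OCc3ccccc3)c(OC)c2)c(OC)c1 | intermediate
7 | methyl 4-{[(1R,2R)-1-[4-(benzyloxy)-3-methoxyphenyl]-1,3-dihydroxypropan-2-yl]oxy}-3-methoxybenzoate | COC(=O)c1ccc(O[C@H](CO)[C@H](O)c2ccc(OCc3ccccc3)c(OC)c2)c(OC)c1 | intermediate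
8 | methyl 4-{[(4R,5R)-4-[4-(benzyloxy)-3-methoxyphenyl]-2,2-dimethyl-1,3-dioxan-5-yl]oxy}-3-methoxybenzoate | COC(=O)c1ccc(O[C@@H]2COC(C)(C)O[C@@H]2c2ccc(OCc3ccccc3)c(OC)c2)c(OC)c1 | intermediate
9 | tert-butyl 3-(aryl A)-3-oxopropanoate | CC(C)(C)OC(=O)CC(=O)c1ccc(O[C@@H]2COC(C)(C)O[C@@H]2c2ccc(OCc3ccccc3)c(OC)c2)c(OC)c1 | intermediate
10 | tert-butyl (3S)-3-(aryl A)-3-hydroxypropanoate | CC(C)(C)OC(=O)C[C@H](O)c1ccc(O[C@@H]2COC(C)(C)O[C@@H]2c2ccc(OCc3ccccc3)c(OC)c2)c(OC)c1 | intermediate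
11 | 1,3-dichloropropan-2-one | ClCC(=O)CCl | starting material
12 | dilithium alkoxide (Z)-enolate of 10 (not isolated) | [Li+].[Li+].CC(C)(C)O/C([O-])=C/[C@H]([O-])c1ccc(O[C@@H]2COC(C)(C)O[C@@H]2c2ccc(OCc3ccccc3)c(OC)c2)c(OC)c1 | intermediate
13 | dilithium salt of tert-butyl (2S,3S)-3-(aryl A)-2-(1,3-dichloro-2-hydroxypropan-2-yl)-3-hydroxypropanoate (not isolated) | [Li+].[Li+].CC(C)(C)OC(=O)[C@@H]([C@H]([O-])c1ccc(O[C@@H]2COC(C)(C)O[C@@H]2c2ccc(OCc3ccccc3)c(OC)c2)c(OC)c1)C([O-])(CCl)CCl | intermediate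
14 | lithium alkoxide of tert-butyl (2S,3S,4S)-2-(aryl A)-4-(chloromethyl)-4-hydroxytetrahydrofuran-3-carboxylate, oxygen at C4 cis to ester and aryl (not isolated) | [Li+].CC(C)(C)OC(=O)[C@H]1[C@@H](c3ccc(O[C@@H]4COC(C)(C)O[C@@H]4c4ccc(OCc5ccccc5)c(OC)c4)c(OC)c3)OC[C@]1([O-])CCl | intermediate
15 | tert-butyl (3R,6S,7S)-6-(aryl A)-1,5-dioxaspiro[2.4]heptane-7-carboxylate | CC(C)(C)OC(=O)[C@H]1[C@@H](c3ccc(O[C@@H]4COC(C)(C)O[C@@H]4c4ccc(OCc5ccccc5)c(OC)c4)c(OC)c3)OC[C@]12CO2 | intermediate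
16 | 1-(benzyloxy)-4-bromo-2-methoxybenzene | COc1cc(Br)ccc1OCc1ccccc1 | starting material
17 | [4-(benzyloxy)-3-methoxyphenyl]magnesium bromide (not isolated) | COc1cc([Mg]Br)ccc1OCc1ccccc1 | intermediate
18 | tert-butyl (2S,3S,4S)-2-(aryl A)-4-[4-(benzyloxy)-3-methoxybenzyl]-4-hydroxytetrahydrofuran-3-carboxylate | CC(C)(C)OC(=O)[C@H]1[C@@H](c3ccc(O[C@@H]4COC(C)(C)O[C@@H]4c4ccc(OCc5ccccc5)c(OC)c4)c(OC)c3)OC[C@]1(O)Cc1ccc(OCc2ccccc2)c(OC)c1 | intermediate
19 | tert-butyl (2S,3S,4S)-2-(aryl A)-4-[4-(benzyloxy)-3-methoxybenzyl]-4-[(triethylsilyl)oxy]tetrahydrofuran-3-carboxylate | CC(C)(C)OC(=O)[C@H]1[C@@H](c3ccc(O[C@@H]4COC(C)(C)O[C@@H]4c4ccc(OCc5ccccc5)c(OC)c4)c(OC)c3)OC[C@]1(O[Si](CC)(CC)CC)Cc1ccc(OCc2ccccc2)c(OC)c1 | intermediate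
20 | tert-butyl (2S,3R,4S)-2-(aryl A)-4-[4-(benzyloxy)-3-methoxybenzyl]-4-[(triethylsilyl)oxy]tetrahydrofuran-3-carboxylate | CC(C)(C)OC(=O)[C@@H]1[C@@H](c3ccc(O[C@@H]4COC(C)(C)O[C@@H]4c4ccc(OCc5ccccc5)c(OC)c4)c(OC)c3)OC[C@]1(O[Si](CC)(CC)CC)Cc1ccc(OCc2ccccc2)c(OC)c1 | intermediate
21 | {(2S,3R,4S)-2-(aryl A)-4-[4-(benzyloxy)-3-methoxybenzyl]-4-[(triethylsilyl)oxy]tetrahydrofuran-3-yl}methanol | OC[C@@H]1[C@@H](c3ccc(O[C@@H]4COC(C)(C)O[C@@H]4c4ccc(OCc5ccccc5)c(OC)c4)c(OC)c3)OC[C@]1(O[Si](CC)(CC)CC)Cc1ccc(OCc2ccccc2)c(OC)c1 | intermediate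
22 | (2S,3R,4S)-2-(4-{[(1R,2R)-1-[4-(benzyloxy)-3-methoxyphenyl]-1,3-dihydroxypropan-2-yl]oxy}-3-methoxyphenyl)-4-[4-(benzyloxy)-3-methoxybenzyl]-3-(hydroxymethyl)tetrahydrofuran-4-ol | OC[C@@H]1[C@@H](c3ccc(O[C@H](CO)[C@H](O)c4ccc(OCc5ccccc5)c(OC)c4)c(OC)c3)OC[C@]1(O)Cc1ccc(OCc2ccccc2)c(OC)c1 | intermediate
23 | (2S,3R,4S)-2-(4-{[(1R,2R)-1,3-dihydroxy-1-(4-hydroxy-3-methoxyphenyl)propan-2-yl]oxy}-3-methoxyphenyl)-4-(4-hydroxy-3-methoxybenzyl)-3-(hydroxymethyl)tetrahydrofuran-4-ol | COc1cc(C[C@@]2(O)CO[C@H](c3ccc(O[C@H](CO)[C@H](O)c4ccc(O)c(OC)c4)c(OC)c3)[C@H]2CO)ccc1O | target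

Total step count: 13. Longest linear sequence: 13 steps (1 and 2 to 23).

Steps most likely to fail

1. Step 7. The aldol addition may lose to enolisation or SN2 alkylation of the dichloroketone. The two chloromethyl arms may also be poorly discriminated if the tertiary alkoxide closes the oxirane before the ether ring forms. Fallback, from 10 back to 15: dianion 12 is added at −78 °C to oxetan-3-one, which cannot enolise usefully and offers no competing epoxide closure, to give tert-butyl (2S,3S)-3-(aryl A)-3-hydroxy-2-(3-hydroxyoxetan-3-yl)propanoate F1. Sc(OTf)3 (5 mol %) in CH2Cl2 at 0 °C should then let the benzylic hydroxyl open the oxetane (5-exo-tet) on the arm that leaves the hydroxymethyl group trans to the ester, giving tert-butyl (2S,3S)-2-(aryl A)-4-hydroxy-4-(hydroxymethyl)tetrahydrofuran-3-carboxylate F2. TsCl in pyridine gives the primary tosylate F3, which DBU closes to spiro-epoxide 15.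

2. Step 10. Epimerisation may be incomplete, or β-elimination of the silyloxy group from the ester enolate may compete. Fallback, from 19 back to 21: LiAlH4 gives the cis-2,3 primary alcohol F4 and Dess–Martin periodinane the cis-2,3 aldehyde F5. The aldehyde is far more acidic than the ester and is equilibrated with Et3N in CH2Cl2 to the trans-2,3 aldehyde F6; NaBH4 then gives 21.

3. Step 8. The Grignard reagent may deprotonate α to the ester, with E1cB opening of the oxirane, or attack the ester, instead of undergoing the copper-catalysed opening. Fallback, from 10 back to 18, with the aryl ring brought in on the ketone so that no epoxide has to be opened: commercial [4-(benzyloxy)-3-methoxyphenyl]acetic acid is converted by oxalyl chloride into the acid chloride F7, by TMSCHN2 into the diazoketone F8 and by HCl into 1-[4-(benzyloxy)-3-methoxyphenyl]-3-chloropropan-2-one F9. Dianion 12 is added to F9 at −78 °C to give the dilithium dialkoxide F10, which on warming closes the tetrahydrofuran (5-exo-tet) to 18. In this variant C4 is fixed by the face of the aldol addition, and its epimer would have to be removed by chromatography.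

Further compounds
F1 | step 7 | tert-butyl (2S,3S)-3-(aryl A)-3-hydroxy-2-(3-hydroxyoxetan-3-yl)propanoate | CC(C)(C)OC(=O)[C@@H]([C@H](O)c1ccc(O[C@@H]2COC(C)(C)O[C@@H]2c2ccc(OCc3ccccc3)c(OC)c2)c(OC)c1)C1(O)COC1
F2 | step 7 | tert-butyl (2S,3S)-2-(aryl A)-4-hydroxy-4-(hydroxymethyl)tetrahydrofuran-3-carboxylate, C4 hydroxyl cis to ester and aryl | CC(C)(C)OC(=O)[C@H]1[C@@H](c3ccc(O[C@@H]4COC(C)(C)O[C@@H]4c4ccc(OCc5ccccc5)c(OC)c4)c(OC)c3)OC[C@]1(O)CO
F3 | step 7 | primary tosylate of F2 | CC(C)(C)OC(=O)[C@H]1[C@@H](c3ccc(O[C@@H]4COC(C)(C)O[C@@H]4c4ccc(OCc5ccccc5)c(OC)c4)c(OC)c3)OC[C@]1(O)COS(=O)(=O)c1ccc(C)cc1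
F4 | step 10 | {(2S,3S,4S)-2-(aryl A)-4-[4-(benzyloxy)-3-methoxybenzyl]-4-[(triethylsilyl)oxy]tetrahydrofuran-3-yl}methanol | OC[C@H]1[C@@H](c3ccc(O[C@@H]4COC(C)(C)O[C@@H]4c4ccc(OCc5ccccc5)c(OC)c4)c(OC)c3)OC[C@]1(O[Si](CC)(CC)CC)Cc1ccc(OCc2ccccc2)c(OC)c1
F5 | step 10 | (2S,3S,4S)-2-(aryl A)-4-[4-(benzyloxy)-3-methoxybenzyl]-4-[(triethylsilyl)oxy]tetrahydrofuran-3-carbaldehyde | O=C[C@H]1[C@@H](c3ccc(O[C@@H]4COC(C)(C)O[C@@H]4c4ccc(OCc5ccccc5)c(OC)c4)c(OC)c3)OC[C@]1(O[Si](CC)(CC)CC)Cc1ccc(OCc2ccccc2)c(OC)c1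
F6 | step 10 | (2S,3R,4S)-2-(aryl A)-4-[4-(benzyloxy)-3-methoxybenzyl]-4-[(triethylsilyl)oxy]tetrahydrofuran-3-carbaldehyde | O=C[C@@H]1[C@@H](c3ccc(O[C@@H]4COC(C)(C)O[C@@H]4c4ccc(OCc5ccccc5)c(OC)c4)c(OC)c3)OC[C@]1(O[Si](CC)(CC)CC)Cc1ccc(OCc2ccccc2)c(OC)c1
F7 | step 8 | [4-(benzyloxy)-3-methoxyphenyl]acetyl chloride | COc1cc(CC(Cl)=O)ccc1OCc1ccccc1
F8 | step 8 | 1-[4-(benzyloxy)-3-methoxyphenyl]-3-diazopropan-2-one | COc1cc(CC(=O)C=[N+]=[N-])ccc1OCc1ccccc1
F9 | step 8 | 1-[4-(benzyloxy)-3-methoxyphenyl]-3-chloropropan-2-one | COc1cc(CC(=O)CCl)ccc1OCc1ccccc1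
F10 | step 8 | dilithium salt of tert-butyl (2S,3S)-3-(aryl A)-2-{1-[4-(benzyloxy)-3-methoxyphenyl]-3-chloro-2-hydroxypropan-2-yl}-3-hydroxypropanoate | [Li+].[Li+].CC(C)(C)OC(=O)[C@@H]([C@H]([O-])c1ccc(O[C@@H]2COC(C)(C)O[C@@H]2c2ccc(OCc3ccccc3)c(OC)c2)c(OC)c1)[C@]([O-])(CCl)Cc1ccc(OCc2ccccc2)c(OC)c1
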